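## Retrosynthetic overview

1. The only ring is the α,β-unsaturated δ-lactone (diterpene numbering: C1 = CH2OH, C8 = ring carbinol, C18 = ring C=O, C19 = CH2OAc). It is closed as in the presumed biosynthesis, by attack of O8 on the C18 carboxyl of a (10Z)-8-hydroxy-18-oate.
2. That seco-ester is generated in the same flask by a catalytic asymmetric vinylogous aldol reaction (C8–C9) between an α-homoprenyl but-3-enoate and an (E)-2-(acetoxymethyl)enal. This sets C8 (S), and the aldolate lactonises at once.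
3. Enal (C1–C8 and C19): nerol (2Z geometry bought) → silyl ether → ozonolytic truncation → addition of an acrolein α-anion equivalent with acetylation → allylic acetate 1,3-shift (sets 6E, places OAc on C19).
4. Donor (C9–C18): deconjugative α-alkylation of methyl crotonate with homoprenyl bromide.
5. Order: the lactone ring forms in step 6; desilylation ends the route.

Assumption: the target is taken exactly as drawn (C8 = S, 2Z, 6E), and the ligand antipode named in step 6 is assumed to direct the dienolate to the Si face of the aldehyde; if a first run shows the opposite sense, the other antipode is used.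

## Route

Step 1
Reactants: 1 nerol
Product: 2 tert-butyl{[(2Z)-3,7-dimethylocta-2,6-dien-1-yl]oxy}diphenylsilane
Conditions: TBDPSCl, imidazole, CH2Cl2, 0 °C → rt
Reagents that add atoms: tert-butyl(chloro)diphenylsilane, CC(C)(C)[Si](Cl)(c1ccccc1)c1ccccc1
Why: Imidazole-promoted silyl ether formation on a primary allylic alcohol is reliable, the bulky acid-tolerant silyl group survives steps 2 to 6 and shields the 2,3-olefin, and the bought 2Z geometry is untouched (no stereocentre formed).

Step 2
Reactants: 2 tert-butyl{[(2Z)-3,7-dimethylocta-2,6-dien-1-yl]oxy}diphenylsilane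
Product: 4 (4Z)-6-[(tert-butyldiphenylsilyl)oxy]-4-methylhex-4-enal, via secondary ozonide 3 (not isolated)
Conditions: O3 (1.0 equiv, metered), CH2Cl2, −78 °C; then PPh3, −78 °C → rt
Reagents that add atoms: ozone, [O-][O+]=O
Why: In this chemoselective ozonolysis (Criegee mechanism) the isopropylidene olefin is more electron-rich and less hindered than the olefin bearing the inductively withdrawing, bulky allylic silyloxy group, so one equivalent of ozone cleaves it first and PPh3 reduces the ozonide to the aldehyde (no stereocentre formed).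

Step 3
Reactants: 4 (4Z)-6-[(tert-butyldiphenylsilyl)oxy]-4-methylhex-4-enal; 5 2-bromo-3,3-diethoxyprop-1-ene
Product: 8 (6Z)-8-[(tert-butyldiphenylsilyl)oxy]-1,1-diethoxy-6-methyl-2-methylideneoct-6-en-3-yl acetate (racemic), via 2-lithioacrolein acetal 6 (not isolated), via lithium alkoxide adduct 7 (not isolated)
Conditions: 5, n-BuLi, THF, −78 °C; then 4, −78 °C; then Ac2O, −78 → 0 °C
Reagents that add atoms: acetic anhydride, CC(=O)OC(C)=O
Why: Bromine–lithium exchange gives the acrolein α-anion equivalent, which adds 1,2 to the aldehyde at −78 °C (a stoichiometric stand-in for a Morita–Baylis–Hillman reaction with acrolein), and the alkoxide is acetylated in situ; the new carbinol centre is racemic and is erased in step 4.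

Step 4
Reactants: 8 (6Z)-8-[(tert-butyldiphenylsilyl)oxy]-1,1-diethoxy-6-methyl-2-methylideneoct-6-en-3-yl acetate
Product: 10 (2E,6Z)-2-(acetoxymethyl)-8-[(tert-butyldiphenylsilyl)oxy]-6-methylocta-2,6-dienal, via methylene aldehyde 9 (not isolated)
Conditions: (COOH)2 (cat.), wet SiO2, CH2Cl2, rt; filter; then DABCO (20 mol %), THF, rt
Reagents that add atoms: water, O
Why: Mild acetal hydrolysis unmasks the 2-methylene aldehyde, whose secondary allylic acetate undergoes DABCO-catalysed SN2'–SN2 1,3-transposition (Morita–Baylis–Hillman acetate isomerisation) to the thermodynamically preferred trisubstituted enal with CHO trans to the chain, which fixes the 6E olefin, puts the acetate on C19 and removes the racemic centre.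

Step 5
Reactants: 11 methyl (2E)-but-2-enoate; 12 5-bromo-2-methylpent-2-ene
Product: 14 methyl 2-ethenyl-6-methylhept-5-enoate (racemic), via lithium dienolate 13 (not isolated)
Conditions: LiN(iPr)2, HMPA, THF, −78 °C; then 12, −78 °C → rt
Reagents that add atoms: none
Why: Kinetic γ-deprotonation of the crotonate and alkylation of the dienolate at its α-carbon (deconjugative α-alkylation of an enoate) gives the β,γ-unsaturated ester; the α-centre is racemic and is destroyed on enolisation in step 6.

Step 6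
Reactants: 10 (2E,6Z)-2-(acetoxymethyl)-8-[(tert-butyldiphenylsilyl)oxy]-6-methylocta-2,6-dienal; 14 methyl 2-ethenyl-6-methylhept-5-enoate
Product: 16 (6S)-6-[(2E,6Z)-1-acetoxy-8-[(tert-butyldiphenylsilyl)oxy]-6-methylocta-2,6-dien-2-yl]-3-(4-methylpent-3-en-1-yl)-5,6-dihydro-2H-pyran-2-one, via seco hydroxy ester 15 (not isolated)
Conditions: [Cu(CH3CN)4]PF6 (10 mol %), (S)-DTBM-SEGPHOS (11 mol %), 2-tert-butyl-1,1,3,3-tetramethylguanidine (20 mol %), 14 (2 equiv), 5 Å MS, THF, −20 °C → rt
Reagents that add atoms: none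
Why: Proposed new method: the closest known reaction type is the direct asymmetric vinylogous aldol–lactonisation of unbranched β,γ-unsaturated esters with aldehydes under soft enolisation by a monovalent-copper bisphosphine complex and an amine base, extended here to an α-branched donor and an α-acetoxymethyl enal; the copper dienolate of 14 reacts at its γ-carbon because α-attack would build a reversible, congested quaternary centre, the α-substituent enforces the s-cis dienolate so that the closed eight-membered transition state gives the (Z)-enoate 15 after ligand-controlled Si-face addition to the aldehyde (C8 = S), and the C8 alkoxide, held cis to the ester, expels methoxide to close the lactone as the 8-hydroxy-18-oic acid would in the biosynthesis.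

Step 7
Reactants: 16 (6S)-6-[(2E,6Z)-1-acetoxy-8-[(tert-butyldiphenylsilyl)oxy]-6-methylocta-2,6-dien-2-yl]-3-(4-methylpent-3-en-1-yl)-5,6-dihydro-2H-pyran-2-one
Product: 17 (6S)-6-[(2E,6Z)-1-acetoxy-8-hydroxy-6-methylocta-2,6-dien-2-yl]-3-(4-methylpent-3-en-1-yl)-5,6-dihydro-2H-pyran-2-one
Conditions: HF·pyridine, pyridine, THF, 0 °C → rt
Reagents that add atoms: none
Why: Buffered fluoride-mediated desilylation cleaves only the Si–O bond, leaving the acetate, the lactone, the allylic C8–O bond and the C8 stereocentre untouched.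

## Compound list

1 | nerol, (2Z)-3,7-dimethylocta-2,6-dien-1-ol | CC(C)=CCC/C(C)=C\CO | starting material
2 | tert-butyl{[(2Z)-3,7-dimethylocta-2,6-dien-1-yl]oxy}diphenylsilane | CC(C)=CCC/C(C)=C\CO[Si](c1ccccc1)(c1ccccc1)C(C)(C)C | intermediate
3 | 3-{(3Z)-5-[(tert-butyldiphenylsilyl)oxy]-3-methylpent-3-en-1-yl}-5,5-dimethyl-1,2,4-trioxolane (racemic) | CC1(C)OOC(CC/C(C)=C\CO[Si](c2ccccc2)(c2ccccc2)C(C)(C)C)O1 | intermediate
4 | (4Z)-6-[(tert-butyldiphenylsilyl)oxy]-4-methylhex-4-enal | O=CCC/C(C)=C\CO[Si](c1ccccc1)(c1ccccc1)C(C)(C)C | intermediate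
5 | 2-bromo-3,3-diethoxyprop-1-ene (2-bromoacrolein diethyl acetal) | C=C(Br)C(OCC)OCC | starting material
6 | (3,3-diethoxyprop-1-en-2-yl)lithium | [Li]C(=C)C(OCC)OCC | intermediate
7 | lithium (6Z)-8-[(tert-butyldiphenylsilyl)oxy]-1,1-diethoxy-6-methyl-2-methylideneoct-6-en-3-olate (racemic) | [Li]OC(CC/C(C)=C\CO[Si](c1ccccc1)(c1ccccc1)C(C)(C)C)C(=C)C(OCC)OCC | intermediate
8 | (6Z)-8-[(tert-butyldiphenylsilyl)oxy]-1,1-diethoxy-6-methyl-2-methylideneoct-6-en-3-yl acetate (racemic) | CC(=O)OC(CC/C(C)=C\CO[Si](c1ccccc1)(c1ccccc1)C(C)(C)C)C(=C)C(OCC)OCC | intermediate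
9 | (6Z)-8-[(tert-butyldiphenylsilyl)oxy]-6-methyl-2-methylidene-1-oxooct-6-en-3-yl acetate (racemic) | CC(=O)OC(CC/C(C)=C\CO[Si](c1ccccc1)(c1ccccc1)C(C)(C)C)C(=C)C=O | intermediate
10 | (2E,6Z)-2-(acetoxymethyl)-8-[(tert-butyldiphenylsilyl)oxy]-6-methylocta-2,6-dienal | CC(=O)OC/C(C=O)=C\CC/C(C)=C\CO[Si](c1ccccc1)(c1ccccc1)C(C)(C)C | intermediate
11 | methyl (2E)-but-2-enoate (methyl crotonate) | C/C=C/C(=O)OC | starting material
12 | 5-bromo-2-methylpent-2-ene (homoprenyl bromide) | CC(C)=CCCBr | starting material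
13 | lithium 1-methoxybuta-1,3-dien-1-olate | C=CC=C(OC)O[Li] | intermediate
14 | methyl 2-ethenyl-6-methylhept-5-enoate (racemic) | COC(=O)C(C=C)CCC=C(C)C | intermediate
15 | methyl (2Z,5S,6E,10Z)-6-(acetoxymethyl)-12-[(tert-butyldiphenylsilyl)oxy]-5-hydroxy-10-methyl-2-(4-methylpent-3-en-1-yl)dodeca-2,6,10-trienoate | CC(=O)OC/C(=C\CC/C(C)=C\CO[Si](c1ccccc1)(c1ccccc1)C(C)(C)C)[C@@H](O)C/C=C(/CCC=C(C)C)C(=O)OC | intermediate
16 | (6S)-6-[(2E,6Z)-1-acetoxy-8-[(tert-butyldiphenylsilyl)oxy]-6-methylocta-2,6-dien-2-yl]-3-(4-methylpent-3-en-1-yl)-5,6-dihydro-2H-pyran-2-one | CC(=O)OC/C(=C\CC/C(C)=C\CO[Si](c1ccccc1)(c1ccccc1)C(C)(C)C)[C@@H]2CC=C(CCC=C(C)C)C(=O)O2 | intermediate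
17 | (6S)-6-[(2E,6Z)-1-acetoxy-8-hydroxy-6-methylocta-2,6-dien-2-yl]-3-(4-methylpent-3-en-1-yl)-5,6-dihydro-2H-pyran-2-one (CNP0179839.2) | CC(=O)OC/C(=C\CC/C(C)=C\CO)[C@@H]1CC=C(CCC=C(C)C)C(=O)O1 | target

## Step count and risks

Total steps: 7. Longest linear sequence: 6 (steps 1, 2, 3, 4, 6, 7 from nerol); step 5 is a one-step side branch.

Most likely to fail, first: step 6. The α-branched ester 14 may enolise too slowly under soft conditions. Enal 10 is a Morita–Baylis–Hillman-type acetate that can lose acetate by SN2' attack or by γ-deprotonation and elimination. The C8 alkoxide can also take the acetyl group from O19; this is reversible and should be drained by the irreversible lactonisation. The enantioselectivity for this substrate pair is untested. The fallback sets out from 10 and 14 and comes back at 16. Ester 14 is converted (LiN(iPr)2, TBSCl, HMPA, THF, −78 °C) into the silyl ketene acetal tert-butyl{[1-methoxy-2-(4-methylpent-3-en-1-yl)buta-1,3-dien-1-yl]oxy}dimethylsilane F1. A Lewis-base-catalysed vinylogous Mukaiyama aldol reaction of this with 10 (SiCl4, chiral binaphthyldiamine bisphosphoramide of the antipode giving Si-face attack, iPr2NEt, CH2Cl2, −78 °C) gives the open-chain methyl (2E,5S,6E,10Z)-6-(acetoxymethyl)-12-[(tert-butyldiphenylsilyl)oxy]-5-hydroxy-10-methyl-2-(4-methylpent-3-en-1-yl)dodeca-2,6,10-trienoate F2. This cannot lactonise until the conjugated enoate is photoisomerised (E to Z, about 300 nm, with a trace of camphorsulfonic acid); the Z isomer then closes to 16.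

Second: step 4. The unmasked 2-methylene aldehyde 9 may oligomerise, or DABCO may give ammonium adducts or an E/Z mixture instead of a clean 1,3-shift. The fallback sets out from 4 and comes back at 10, building the enal without any allylic transposition:
- Wittig reaction of 4 with Ph3P=CHCHO (toluene, 80 °C) gives (2E,6Z)-8-[(tert-butyldiphenylsilyl)oxy]-6-methylocta-2,6-dienal F3.
- α-Iodination (I2, DMAP, K2CO3, THF/H2O) gives (2Z,6Z)-8-[(tert-butyldiphenylsilyl)oxy]-2-iodo-6-methylocta-2,6-dienal F4, with CHO still trans to the chain.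
- Stille coupling with Bu3SnCH2OH (Pd(PPh3)4, dioxane, 80 °C) gives (2E,6Z)-8-[(tert-butyldiphenylsilyl)oxy]-2-(hydroxymethyl)-6-methylocta-2,6-dienal F5.
- Acetylation (Ac2O, pyridine, 0 °C) gives 10.

Third: step 2. The two trisubstituted olefins may not be distinguished well enough by ozone, giving over-cleavage. The fallback sets out from 2 and comes back at 4, using terminal-selective bromohydrin formation instead of ozonolysis:
- NBS in THF/H2O at 0 °C gives (6Z)-3-bromo-8-[(tert-butyldiphenylsilyl)oxy]-2,6-dimethyloct-6-en-2-ol F6.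
- K2CO3 in MeOH closes it to tert-butyl{[(2Z)-5-(3,3-dimethyloxiran-2-yl)-3-methylpent-2-en-1-yl]oxy}diphenylsilane F7.
- H5IO6 in THF/H2O cleaves the epoxide to 4.

## Further compounds

F1 | step 6 | tert-butyl{[1-methoxy-2-(4-methylpent-3-en-1-yl)buta-1,3-dien-1-yl]oxy}dimethylsilane | C=CC(CCC=C(C)C)=C(OC)O[Si](C)(C)C(C)(C)C
F2 | step 6 | methyl (2E,5S,6E,10Z)-6-(acetoxymethyl)-12-[(tert-butyldiphenylsilyl)oxy]-5-hydroxy-10-methyl-2-(4-methylpent-3-en-1-yl)dodeca-2,6,10-trienoate | CC(=O)OC/C(=C\CC/C(C)=C\CO[Si](c1ccccc1)(c1ccccc1)C(C)(C)C)[C@@H](O)C/C=C(\CCC=C(C)C)C(=O)OC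
F3 | step 4 | (2E,6Z)-8-[(tert-butyldiphenylsilyl)oxy]-6-methylocta-2,6-dienal | O=C/C=C/CC/C(C)=C\CO[Si](c1ccccc1)(c1ccccc1)C(C)(C)C
F4 | step 4 | (2Z,6Z)-8-[(tert-butyldiphenylsilyl)oxy]-2-iodo-6-methylocta-2,6-dienal | O=C/C(I)=C/CC/C(C)=C\CO[Si](c1ccccc1)(c1ccccc1)C(C)(C)C
F5 | step 4 | (2E,6Z)-8-[(tert-butyldiphenylsilyl)oxy]-2-(hydroxymethyl)-6-methylocta-2,6-dienal | OC/C(C=O)=C\CC/C(C)=C\CO[Si](c1ccccc1)(c1ccccc1)C(C)(C)C
F6 | step 2 | (6Z)-3-bromo-8-[(tert-butyldiphenylsilyl)oxy]-2,6-dimethyloct-6-en-2-ol (racemic) | CC(C)(O)C(Br)CC/C(C)=C\CO[Si](c1ccccc1)(c1ccccc1)C(C)(C)C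
F7 | step 2 | tert-butyl{[(2Z)-5-(3,3-dimethyloxiran-2-yl)-3-methylpent-2-en-1-yl]oxy}diphenylsilane (racemic) | CC1(C)OC1CC/C(C)=C\CO[Si](c2ccccc2)(c2ccccc2)C(C)(C)C
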